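**Plan** (abietane numbering: C10 = quaternary benzylic carbon with the C20 methyl and the C1–C3 acid chain, C5 = CH carrying isopropenyl carbon C4, C6 = CH2, C7 = ketone, arene C8, C9, C11 OH, C12 OMe, C13 isopropyl, C14 OH)
Enabling feature: ring B (C5–C10) is a masked naphthalene ring, with the stereocentres C5 and C10 on adjacent carbons, oxygen on C7 and a one-carbon branch on C10; it maps onto a 4-methoxy-1-naphthyl oxazoline whose C=N carbon is C20.
Cuts: C4–C5 and C10–C1 in one flask (2-propenyllithium addition to the naphthyl oxazoline, allylation of the azaenolate, no ring closes); then C9–C11 and C8–C14 (aryllithium addition to an isopropyl methoxy cyclobutenedione and ring expansion).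
Forward: the benzene ring of 4-methoxybenzonitrile becomes ring B, ring C is annulated onto it to give a hexasubstituted naphthalene, and ring B is then dearomatised. Afterwards oxazoline → C20 methyl, enol ether → C7 ketone, allyl → propanoic acid, and the C11/C14 methyl ethers → hydroquinone by way of the quinone.
Stereochemistry: C5 comes from the tert-leucinol oxazoline (face of organolithium delivery), C10 from alkylation anti to the new C5 substituent; neither centre can epimerise later.

Key step: step 6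

Assumption: the lithium reagent is taken to be delivered from the oxazoline nitrogen to the ring face remote from the tert-butyl group, as in unsubstituted 4-tert-butyl-2-(1-naphthyl)oxazolines; on this model the (R)-auxiliary leads to the (5S,10S) series, and the peri-methoxy group is taken not to reverse it.

Step 1
Reactants: 1 4-methoxybenzonitrile; 2 (R)-tert-leucinol
Product: 3 (R)-4-tert-butyl-2-(4-methoxyphenyl)-4,5-dihydrooxazole
Conditions: ZnCl2 (5 mol %), PhCl, reflux
Reagents that add atoms: none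
Why: Lewis-acid-catalysed condensation of a nitrile with a 1,2-amino alcohol (Witte–Seeliger oxazoline synthesis) should close the oxazoline with loss of ammonia and leave the stereocentre of 2 untouched.

Step 2
Reactants: 4 dimethyl squarate; 5 isopropylmagnesium chloride
Product: 7 3-isopropyl-4-methoxycyclobut-3-ene-1,2-dione, via hydroxycyclobutenone 6 (not isolated)
Conditions: i-PrMgCl, THF, −78 °C; aq. NH4Cl; crude 6, 12 M HCl (cat.), CH2Cl2, rt
Reagents that add atoms: water, O
Why: 1,2-addition of the Grignard reagent to one squarate carbonyl, then acid-promoted ionisation of the tertiary carbinol and hydrolysis of the vinylogous oxocarbenium ion with loss of methanol, is the standard entry to 3-alkyl-4-alkoxycyclobutenediones.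

Step 3
Reactants: 3 (R)-4-tert-butyl-2-(4-methoxyphenyl)-4,5-dihydrooxazole; 7 3-isopropyl-4-methoxycyclobut-3-ene-1,2-dione
Product: 9 4-{2-[(R)-4-tert-butyl-4,5-dihydrooxazol-2-yl]-5-methoxyphenyl}-4-hydroxy-2-isopropyl-3-methoxycyclobut-2-en-1-one (both carbinol epimers), via aryllithium 8 (not isolated)
Conditions: s-BuLi, TMEDA, THF, −78 °C; cannulated into 7, THF, −78 °C; aq. NH4Cl
Reagents that add atoms: sec-butyllithium, CCC(C)[Li] (its lithium is found only in 8)
Why: directed ortho-metalation next to the oxazoline (a stronger director than the para methoxy group) and 1,2-addition of the aryllithium to the ketone-like carbonyl of 7 beside the methoxy-bearing carbon (the other carbonyl is a vinylogous ester) should give 9, whose uncontrolled carbinol centre is erased in step 4.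

Step 4
Reactants: 9 4-aryl-4-hydroxycyclobutenone from step 3
Product: 11 (R)-4-tert-butyl-2-(6-isopropyl-4,5,7,8-tetramethoxynaphthalen-1-yl)-4,5-dihydrooxazole, via naphthalenediol 10 (not isolated)
Conditions: p-xylene (degassed), reflux; solvent exchange, NaH, MeI, DMF, 0 °C → rt, under Ar
Reagents that add atoms: iodomethane, CI
Why: Moore ring expansion (4π-electrocyclic opening to an aryl vinylketene, 6π-closure onto the only free ortho carbon, tautomerisation) should give the naphthalene-1,4-diol with the OH, OMe, isopropyl, OH order of C11–C14, and Williamson methylation of the bis-phenoxide in the same flask forestalls air oxidation.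

Step 5
Reactants: 12 2-bromopropene
Product: 13 2-propenyllithium (ether solution used at once)
Conditions: t-BuLi (2.0 equiv), Et2O, −78 °C
Reagents that add atoms: tert-butyllithium, [Li]C(C)(C)C
Why: bromine–lithium exchange at an sp2 carbon, the second equivalent of t-BuLi destroying the tert-butyl bromide that forms.

Step 6
Reactants: 11 (R)-4-tert-butyl-2-(6-isopropyl-4,5,7,8-tetramethoxynaphthalen-1-yl)-4,5-dihydrooxazole; 13 2-propenyllithium; 14 allyl bromide
Product: 16 (R)-4-tert-butyl-2-[(1R,2S)-1-allyl-6-isopropyl-4,5,7,8-tetramethoxy-2-(prop-1-en-2-yl)-1,2-dihydronaphthalen-1-yl]-4,5-dihydrooxazole (allyl trans to isopropenyl), via lithium azaenolate 15 (not isolated)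
Conditions: 13 (2.5 equiv), THF/Et2O, −78 → −40 °C; 14 (6 equiv), −78 → −20 °C; aq. NaHCO3; SiO2 deactivated with Et3N
Reagents that add atoms: none
Why: 2-Propenyllithium coordinates to the oxazoline nitrogen and is delivered suprafacially to C5 (naphthalene C2), a 1,4-addition across C5=C10–C=N that gives the lithium azaenolate 15, which allyl bromide then alkylates at C10 by SN2. The closest known reaction is the tandem organolithium addition–alkylation of chiral 1-naphthyl oxazolines with alkyl or alkenyl lithiums and reactive halides. No ring closes: aromatic ring B becomes a 1,2-dihydronaphthalene and the C6=C7 bond is left as a methyl enol ether, the later C7 ketone. C5 is set by the auxiliary, whose tert-butyl group shields one face of the N–Li complex so that the alkenyl group enters from the other; C10 is set by the substrate, the halide approaching the planar azaenolate anti to the new isopropenyl group, which places allyl trans to isopropenyl and the oxazoline carbon (future C20) cis. The step needs 1,4-addition at C5 and not attack at the C=N carbon, at C7 or metalation of the ring: the C=N carbon is screened by the peri-methoxy and tert-butyl groups, nitrogen-directed delivery reaches only C5, and the weakly basic sp2 lithium reagent favours addition over deprotonation.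

Step 7
Reactants: 16 dihydronaphthyl oxazoline from step 6
Product: 19 (1R,2S)-1-allyl-6-isopropyl-5,7,8-trimethoxy-4-oxo-2-(prop-1-en-2-yl)-1,2,3,4-tetrahydronaphthalene-1-carbaldehyde, via oxazolinium triflate 17 (not isolated), via N-methyloxazolidine 18 (not isolated)
Conditions: MeOTf, CH2Cl2, 0 °C → rt; NaBH4, THF/MeOH (4:1), 0 °C, aq. NH4Cl work-up; oxalic acid, THF/H2O, rt
Reagents that add atoms: methyl trifluoromethanesulfonate, COS(=O)(=O)C(F)(F)F (methyl and triflate only in 17, methyl in 18); water, O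
Why: the standard oxazoline-to-aldehyde unmasking (N-methylation, hydride reduction of the oxazolinium salt to an N,O-acetal whose aminal centre is of no consequence, mild acid hydrolysis) should release the C20 aldehyde, and the same aqueous acid hydrolyses the aryl enol ether to the C7 ketone only after the borohydride is gone; C10 is quaternary and C5 is β to the carbonyls, so nothing epimerises.

Step 8
Reactants: 19 keto aldehyde from step 7
Product: 20 N'-{(E)-[(1R,2S)-1-allyl-6-isopropyl-5,7,8-trimethoxy-4-oxo-2-(prop-1-en-2-yl)-1,2,3,4-tetrahydronaphthalen-1-yl]methylidene}-4-methylbenzenesulfonohydrazide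
Conditions: TsNHNH2 (1.1 equiv), EtOH, rt
Reagents that add atoms: 4-methylbenzenesulfonohydrazide, Cc1ccc(cc1)S(=O)(=O)NN
Why: hydrazone formation should occur only at the aldehyde, since the C7 aryl ketone is flanked by the C14 methoxy group, deactivated by the electron-rich ring and does not condense at room temperature without acid.

Step 9
Reactants: 20 tosylhydrazone from step 8
Product: 22 (3S,4S)-4-allyl-7-isopropyl-5,6,8-trimethoxy-4-methyl-3-(prop-1-en-2-yl)-3,4-dihydronaphthalen-1(2H)-one, via N-borylhydrazine 21 (not isolated)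
Conditions: catecholborane (1.5 equiv), CHCl3, 0 °C; NaOAc·3H2O, reflux
Reagents that add atoms: catecholborane, B1Oc2ccccc2O1 (its boron and oxygens are found only in 21)
Why: Caglioti-type reduction in its catecholborane variant (hydroboration of C=N, then acetate-induced loss of sulfinate and of N2 from the alkyldiazene) should turn CH=N into the C20 methyl under conditions that leave the hindered ketone, both alkenes and both stereocentres untouched.

Step 10
Reactants: 22 allyl ketone from step 9
Product: 24 (3S,4S)-4-(3-hydroxypropyl)-7-isopropyl-5,6,8-trimethoxy-4-methyl-3-(prop-1-en-2-yl)-3,4-dihydronaphthalen-1(2H)-one, via catechol boronate 23 (not isolated)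
Conditions: RhCl(PPh3)3 (2 mol %), catecholborane, THF, rt; aq. NaOH, H2O2, 0 °C
Reagents that add atoms: catecholborane, B1Oc2ccccc2O1 (boron held only in 23); hydrogen peroxide, OO
Why: rhodium-catalysed hydroboration with catecholborane is selective for a monosubstituted alkene over a ketone and over the 1,1-disubstituted isopropenyl group and places boron on the terminal carbon, which alkaline H2O2 then replaces by hydroxyl.

Step 11
Reactants: 24 primary alcohol from step 10
Product: 25 3-[(1S,2S)-6-isopropyl-5,7,8-trimethoxy-1-methyl-4-oxo-2-(prop-1-en-2-yl)-1,2,3,4-tetrahydronaphthalen-1-yl]propanoic acid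
Conditions: TEMPO (20 mol %), PhI(OAc)2 (2.2 equiv), MeCN/H2O (1:1), rt
Reagents that add atoms: water, O
Why: nitroxyl-catalysed oxidation with PhI(OAc)2 in aqueous acetonitrile should take the primary alcohol through the aldehyde hydrate to the acid and spare the alkene, the ketone and the fully substituted arene.

Step 12
Reactants: 25 trimethoxy keto acid from step 11
Product: 26 3-[(1S,2S)-6-isopropyl-7-methoxy-1-methyl-4,5,8-trioxo-2-(prop-1-en-2-yl)-1,2,3,4,5,8-hexahydronaphthalen-1-yl]propanoic acid
Conditions: (NH4)2Ce(NO3)6 (2.5 equiv), MeCN/H2O (2:1), 0 °C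
Reagents that add atoms: water, O
Why: oxidative demethylation of the para-related C11 and C14 methyl ethers by tetravalent cerium should give the para-quinone, the C12 methoxy group being kept as a vinylogous ester.

Step 13
Reactants: 26 quinone from step 12
Product: 27 3-[(1S,2S)-5,8-dihydroxy-6-isopropyl-7-methoxy-1-methyl-4-oxo-2-(prop-1-en-2-yl)-1,2,3,4-tetrahydronaphthalen-1-yl]propanoic acid (target, 5S,10S in abietane numbering)
Conditions: Na2S2O4, EtOAc/H2O, rt, under Ar
Reagents that add atoms: none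
Why: two-electron reduction of the quinone by dithionite should give the hydroquinone without touching ketone, alkene or acid, the C14 hydroxyl being stabilised by its hydrogen bond to the C7 carbonyl.

**Compound list**
1 | 4-methoxybenzonitrile | COc1ccc(C#N)cc1 | starting material
2 | (R)-tert-leucinol [(R)-2-amino-3,3-dimethylbutan-1-ol] | CC(C)(C)[C@H](CO)N | starting material
3 | (R)-4-tert-butyl-2-(4-methoxyphenyl)-4,5-dihydrooxazole | COc1ccc(cc1)C1=N[C@H](C(C)(C)C)CO1 | intermediate
4 | dimethyl squarate (3,4-dimethoxycyclobut-3-ene-1,2-dione) | COC1=C(OC)C(=O)C1=O | starting material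
5 | isopropylmagnesium chloride | CC(C)[Mg]Cl | starting material
6 | 4-hydroxy-4-isopropyl-2,3-dimethoxycyclobut-2-en-1-one (racemic, not isolated) | COC1=C(OC)C(O)(C(C)C)C1=O | intermediate
7 | 3-isopropyl-4-methoxycyclobut-3-ene-1,2-dione | COC1=C(C(C)C)C(=O)C1=O | intermediate
8 | {2-[(R)-4-tert-butyl-4,5-dihydrooxazol-2-yl]-5-methoxyphenyl}lithium (not isolated) | COc1ccc(C2=N[C@H](C(C)(C)C)CO2)c([Li])c1 | intermediate
9 | 4-{2-[(R)-4-tert-butyl-4,5-dihydrooxazol-2-yl]-5-methoxyphenyl}-4-hydroxy-2-isopropyl-3-methoxycyclobut-2-en-1-one (carbinol centre undefined) | COC1=C(C(C)C)C(=O)C1(O)c1cc(OC)ccc1C1=N[C@H](C(C)(C)C)CO1 | intermediate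
10 | (R)-4-tert-butyl-2-(5,8-dihydroxy-6-isopropyl-4,7-dimethoxynaphthalen-1-yl)-4,5-dihydrooxazole (not isolated) | COc1ccc(C2=N[C@H](C(C)(C)C)CO2)c2c(O)c(OC)c(C(C)C)c(O)c12 | intermediate
11 | (R)-4-tert-butyl-2-(6-isopropyl-4,5,7,8-tetramethoxynaphthalen-1-yl)-4,5-dihydrooxazole | COc1ccc(C2=N[C@H](C(C)(C)C)CO2)c2c(OC)c(OC)c(C(C)C)c(OC)c12 | intermediate
12 | 2-bromopropene | C=C(C)Br | starting material
13 | 2-propenyllithium | [Li]C(C)=C | intermediate
14 | allyl bromide | C=CCBr | starting material
15 | lithium azaenolate of the 2-isopropenyl-1,2-dihydronaphthalene (C10=C–N–Li, 2S; not isolated) | C=C(C)[C@@H]1C=C(OC)c2c(OC)c(C(C)C)c(OC)c(OC)c2C1=C1OC[C@@H](C(C)(C)C)N1[Li] | intermediate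
16 | (R)-4-tert-butyl-2-[(1R,2S)-1-allyl-6-isopropyl-4,5,7,8-tetramethoxy-2-(prop-1-en-2-yl)-1,2-dihydronaphthalen-1-yl]-4,5-dihydrooxazole | C=C(C)[C@@H]1C=C(OC)c2c(OC)c(C(C)C)c(OC)c(OC)c2[C@@]1(C3=N[C@H](C(C)(C)C)CO3)CC=C | intermediate
17 | N-methyloxazolinium trifluoromethanesulfonate of 16 (not isolated) | C=C(C)[C@@H]1C=C(OC)c2c(OC)c(C(C)C)c(OC)c(OC)c2[C@@]1(C3=[N+](C)[C@H](C(C)(C)C)CO3)CC=C.[O-]S(=O)(=O)C(F)(F)F | intermediate
18 | (4R)-4-tert-butyl-3-methyl-2-[(1R,2S)-1-allyl-6-isopropyl-4,5,7,8-tetramethoxy-2-(prop-1-en-2-yl)-1,2-dihydronaphthalen-1-yl]oxazolidine (aminal carbon undefined, not isolated) | C=C(C)[C@@H]1C=C(OC)c2c(OC)c(C(C)C)c(OC)c(OC)c2[C@@]1(C3N(C)[C@H](C(C)(C)C)CO3)CC=C | intermediate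
19 | (1R,2S)-1-allyl-6-isopropyl-5,7,8-trimethoxy-4-oxo-2-(prop-1-en-2-yl)-1,2,3,4-tetrahydronaphthalene-1-carbaldehyde | C=C(C)[C@@H]1CC(=O)c2c(OC)c(C(C)C)c(OC)c(OC)c2[C@@]1(C=O)CC=C | intermediate
20 | (E)-tosylhydrazone of 19 | C=C(C)[C@@H]1CC(=O)c2c(OC)c(C(C)C)c(OC)c(OC)c2[C@@]1(/C=N/NS(=O)(=O)c3ccc(C)cc3)CC=C | intermediate
21 | N-(1,3,2-benzodioxaborol-2-yl)-N-alkyl-N'-tosylhydrazine from 20 (not isolated) | C=C(C)[C@@H]1CC(=O)c2c(OC)c(C(C)C)c(OC)c(OC)c2[C@@]1(CN(B3Oc4ccccc4O3)NS(=O)(=O)c3ccc(C)cc3)CC=C | intermediate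
22 | (3S,4S)-4-allyl-7-isopropyl-5,6,8-trimethoxy-4-methyl-3-(prop-1-en-2-yl)-3,4-dihydronaphthalen-1(2H)-one | C=C(C)[C@@H]1CC(=O)c2c(OC)c(C(C)C)c(OC)c(OC)c2[C@@]1(C)CC=C | intermediate
23 | 2-{3-[(1S,2S)-6-isopropyl-5,7,8-trimethoxy-1-methyl-4-oxo-2-(prop-1-en-2-yl)-1,2,3,4-tetrahydronaphthalen-1-yl]propyl}-1,3,2-benzodioxaborole (not isolated) | C=C(C)[C@@H]1CC(=O)c2c(OC)c(C(C)C)c(OC)c(OC)c2[C@@]1(C)CCCB1Oc2ccccc2O1 | intermediate
24 | (3S,4S)-4-(3-hydroxypropyl)-7-isopropyl-5,6,8-trimethoxy-4-methyl-3-(prop-1-en-2-yl)-3,4-dihydronaphthalen-1(2H)-one | C=C(C)[C@@H]1CC(=O)c2c(OC)c(C(C)C)c(OC)c(OC)c2[C@@]1(C)CCCO | intermediate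
25 | 3-[(1S,2S)-6-isopropyl-5,7,8-trimethoxy-1-methyl-4-oxo-2-(prop-1-en-2-yl)-1,2,3,4-tetrahydronaphthalen-1-yl]propanoic acid | C=C(C)[C@@H]1CC(=O)c2c(OC)c(C(C)C)c(OC)c(OC)c2[C@@]1(C)CCC(=O)O | intermediate
26 | 3-[(1S,2S)-6-isopropyl-7-methoxy-1-methyl-4,5,8-trioxo-2-(prop-1-en-2-yl)-1,2,3,4,5,8-hexahydronaphthalen-1-yl]propanoic acid | C=C(C)[C@@H]1CC(=O)C2=C(C(=O)C(OC)=C(C(C)C)C2=O)[C@@]1(C)CCC(=O)O | intermediate
27 | 3-[(1S,2S)-5,8-dihydroxy-6-isopropyl-7-methoxy-1-methyl-4-oxo-2-(prop-1-en-2-yl)-1,2,3,4-tetrahydronaphthalen-1-yl]propanoic acid | C=C(C)[C@@H]1CC(=O)c2c(O)c(C(C)C)c(OC)c(O)c2[C@@]1(C)CCC(=O)O | target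

**Step count**
Total: 13 steps. Longest linear sequence: 11 steps (1, 3, 4, 6, 7, 8, 9, 10, 11, 12, 13); steps 2 and 5 are side branches.

**Steps most likely to fail**

Step 6. The methoxy-rich, peri-crowded naphthalene may be too poor an acceptor: the peri-methoxy group twists the oxazoline out of conjugation, ring metalation may compete, and facial selectivity may be low or reversed. A reversed sense alone would be met by the (S)-auxiliary. The fallback sets out from 11, returns at 19, and replaces the oxazoline by a hindered aryl ester whose facial control comes from an external ligand. N-Methylation (MeOTf) and alkaline hydrolysis (aq. NaOH, MeOH, reflux) should give 6-isopropyl-4,5,7,8-tetramethoxy-1-naphthoic acid F1. Esterification with 2,6-di-tert-butyl-4-methoxyphenol ((CF3CO)2O, toluene) should give 2,6-di-tert-butyl-4-methoxyphenyl 6-isopropyl-4,5,7,8-tetramethoxy-1-naphthoate F2. Conjugate addition of 13 in the presence of stoichiometric 1,2-dimethoxy-1,2-diphenylethane (the antipode that gives the 2S adduct; toluene, −78 °C) and trapping of the ester enolate with 14 should give 2,6-di-tert-butyl-4-methoxyphenyl (1R,2S)-1-allyl-6-isopropyl-4,5,7,8-tetramethoxy-2-(prop-1-en-2-yl)-1,2-dihydronaphthalene-1-carboxylate F3; ligand-controlled addition of organolithiums to hindered aryl naphthoates is known. LiAlH4 (THF, reflux) should release [(1R,2S)-1-allyl-6-isopropyl-4,5,7,8-tetramethoxy-2-(prop-1-en-2-yl)-1,2-dihydronaphthalen-1-yl]methanol F4. Dess–Martin periodinane buffered with pyridine should give (1R,2S)-1-allyl-6-isopropyl-4,5,7,8-tetramethoxy-2-(prop-1-en-2-yl)-1,2-dihydronaphthalene-1-carbaldehyde F5, and aqueous oxalic acid hydrolyses its enol ether to 19.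

Step 12. The oxidant may over-oxidise the substrate, attack the isopropenyl group, or demethylate the C11/C12 pair to the ortho-quinone. The fallback sets out from 25 and returns at 26. BCl3 (CH2Cl2, −78 → 0 °C) should cleave only the C14 methyl ether, which sits ortho to the C7 carbonyl and chelates boron, giving 3-[(1S,2S)-5-hydroxy-6-isopropyl-7,8-dimethoxy-1-methyl-4-oxo-2-(prop-1-en-2-yl)-1,2,3,4-tetrahydronaphthalen-1-yl]propanoic acid F6. PhI(OAc)2 in aqueous acetonitrile then oxidises this para-methoxyphenol to 26 with loss of methanol, under conditions far milder than a one-electron oxidant.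

Step 9. Hydride delivery to the crowded neopentyl C=N bond may be slow, so that reduction of the C7 ketone competes. The fallback sets out from 19 and returns at 22. NaBH4 in EtOH/CH2Cl2 at −78 °C should reduce only the aldehyde, giving (3S,4R)-4-allyl-4-(hydroxymethyl)-7-isopropyl-5,6,8-trimethoxy-3-(prop-1-en-2-yl)-3,4-dihydronaphthalen-1(2H)-one F7. O-Phenyl chlorothionoformate (pyridine, DMAP, CH2Cl2) should give O-{[(1R,2S)-1-allyl-6-isopropyl-5,7,8-trimethoxy-4-oxo-2-(prop-1-en-2-yl)-1,2,3,4-tetrahydronaphthalen-1-yl]methyl} O-phenyl carbonothioate F8. Barton–McCombie deoxygenation (Bu3SnH at high concentration, AIBN, toluene, reflux) then gives 22; the high stannane concentration is meant to outrun 1,2-aryl migration of the primary radical.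

**Further compounds**
F1 | step 6 | 6-isopropyl-4,5,7,8-tetramethoxy-1-naphthoic acid | COc1ccc(C(=O)O)c2c(OC)c(OC)c(C(C)C)c(OC)c12
F2 | step 6 | 2,6-di-tert-butyl-4-methoxyphenyl 6-isopropyl-4,5,7,8-tetramethoxy-1-naphthoate | COc1ccc(C(=O)Oc3c(C(C)(C)C)cc(OC)cc3C(C)(C)C)c2c(OC)c(OC)c(C(C)C)c(OC)c12
F3 | step 6 | 2,6-di-tert-butyl-4-methoxyphenyl (1R,2S)-1-allyl-6-isopropyl-4,5,7,8-tetramethoxy-2-(prop-1-en-2-yl)-1,2-dihydronaphthalene-1-carboxylate | C=C(C)[C@@H]1C=C(OC)c2c(OC)c(C(C)C)c(OC)c(OC)c2[C@@]1(C(=O)Oc3c(C(C)(C)C)cc(OC)cc3C(C)(C)C)CC=C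
F4 | step 6 | [(1R,2S)-1-allyl-6-isopropyl-4,5,7,8-tetramethoxy-2-(prop-1-en-2-yl)-1,2-dihydronaphthalen-1-yl]methanol | C=C(C)[C@@H]1C=C(OC)c2c(OC)c(C(C)C)c(OC)c(OC)c2[C@@]1(CO)CC=C
F5 | step 6 | (1R,2S)-1-allyl-6-isopropyl-4,5,7,8-tetramethoxy-2-(prop-1-en-2-yl)-1,2-dihydronaphthalene-1-carbaldehyde | C=C(C)[C@@H]1C=C(OC)c2c(OC)c(C(C)C)c(OC)c(OC)c2[C@@]1(C=O)CC=C
F6 | step 12 | 3-[(1S,2S)-5-hydroxy-6-isopropyl-7,8-dimethoxy-1-methyl-4-oxo-2-(prop-1-en-2-yl)-1,2,3,4-tetrahydronaphthalen-1-yl]propanoic acid | C=C(C)[C@@H]1CC(=O)c2c(O)c(C(C)C)c(OC)c(OC)c2[C@@]1(C)CCC(=O)O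
F7 | step 9 | (3S,4R)-4-allyl-4-(hydroxymethyl)-7-isopropyl-5,6,8-trimethoxy-3-(prop-1-en-2-yl)-3,4-dihydronaphthalen-1(2H)-one | C=C(C)[C@@H]1CC(=O)c2c(OC)c(C(C)C)c(OC)c(OC)c2[C@@]1(CO)CC=C
F8 | step 9 | O-{[(1R,2S)-1-allyl-6-isopropyl-5,7,8-trimethoxy-4-oxo-2-(prop-1-en-2-yl)-1,2,3,4-tetrahydronaphthalen-1-yl]methyl} O-phenyl carbonothioate | C=C(C)[C@@H]1CC(=O)c2c(OC)c(C(C)C)c(OC)c(OC)c2[C@@]1(COC(=S)Oc3ccccc3)CC=C
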